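**Retrosynthetic overview**

1. Ring A is numbered C1 (CH2OH), C2 (H), C3 (Br), C4 (OH), C5 (OH), C6 (benzyl); ring B is the 3-bromo-4-hydroxyphenyl group. The strategy rests on the two carbon arms at adjacent C1 and C6, with C6 next to the oxygenated C5: a C1–C6 aryne polarised by a C5 methoxy group can take up both arms in one step.
2. Target 20 ⇐ acid 19 (BH3 reduction of the C1 carboxyl) ⇐ 18 (BBr3) ⇐ 17 (bromination at C3, directed by a free C4 hydroxyl beside a C5 methoxy group).
3. 17 ⇐ 16 (selective O-debenzylation) ⇐ phthalide 15 (ionic hydrogenation of the doubly benzylic C–O bond) ⇐ iminolactone 14 (acid hydrolysis).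
4. 14 ⇐ silyl triflate 8 + tert-butyl isocyanide 9 + aldehyde 10 by a three-component aryne coupling (C1–C, C6–C and C–O bonds). This is the only ring closed in the route; rings A and B are bought, and the five-membered ring is opened again in step 6.
5. 8 ⇐ 4-(benzyloxy)-3-methoxyphenol 1 by carbamate-directed lithiation and silylation at C6, then carbamate cleavage and triflation.

Key step: step 4

Remarks on the chemistry:
- Positions C1 to C6 in the text always refer to ring A as numbered above; compound names use their own locants.
- Assumption: the C4 oxygen is carried as a benzyl ether and the C5 oxygen as a methyl ether, so that C4 alone can be freed before bromination. A thiolate demethylation of a C4/C5 dimethyl ether at the free-acid stage would have no dependable preference for C4, because the carboxylate gives little para activation and the hindered C5 methoxy group and the bromine-activated ring B methoxy group compete.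
- The target is achiral; the one stereocentre made on the way is racemic and is removed in step 6.

**Step 1**
Reactants: 1 4-(benzyloxy)-3-methoxyphenol
Product: 2 4-(benzyloxy)-3-methoxyphenyl N-isopropylcarbamate
Conditions: i-PrNCO (1.3 equiv), Et3N (0.2 equiv), CH2Cl2, rt
Reagents that add atoms: isopropyl isocyanate, CC(C)N=C=O
Why: Amine-catalysed addition of the phenol O–H to the isocyanate (carbamoylation) should be clean, since the phenol is the only nucleophilic group present.

**Step 2**
Reactants: 2 4-(benzyloxy)-3-methoxyphenyl N-isopropylcarbamate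
Product: 6 4-(benzyloxy)-3-methoxy-2-(trimethylsilyl)phenyl N-isopropylcarbamate, via N-silyl carbamate 3 (not isolated), via aryllithium 4 (not isolated), via disilyl carbamate 5 (not isolated)
Conditions: TBSOTf (1.1 equiv), TMEDA, Et2O, 0 °C → rt; n-BuLi (2.2 equiv), TMEDA, −78 °C; Me3SiCl, −78 °C → rt; aq. NaHSO4
Reagents that add atoms: chlorotrimethylsilane, C[Si](C)(C)Cl
Why: Directed ortho-metalation: in situ N-silylation masks the N–H, the carbamate oxygen at C1 and the C5 methoxy group then direct n-BuLi/TMEDA cooperatively to C6 between them, Me3SiCl traps the aryllithium, and the acidic work-up hydrolyses the N–Si bond; at −78 °C the complex-induced ring lithiation should outrun deprotonation of the benzyl ether CH2.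

**Step 3**
Reactants: 6 4-(benzyloxy)-3-methoxy-2-(trimethylsilyl)phenyl N-isopropylcarbamate
Product: 8 4-(benzyloxy)-3-methoxy-2-(trimethylsilyl)phenyl trifluoromethanesulfonate, via silylphenol 7 (not isolated)
Conditions: DBU, Et2NH, MeCN, 40 °C; then PhNTf2, rt
Reagents that add atoms: N-phenylbis(trifluoromethanesulfonimide), O=S(=O)(N(c1ccccc1)S(=O)(=O)C(F)(F)F)C(F)(F)F
Why: DBU-induced E1cB cleavage of the N-monoalkyl carbamate releases the phenoxide (the isocyanate is scavenged by Et2NH as a urea), and O-triflation by PhNTf2 in the same pot avoids handling the ortho-silyl phenol, whose C–Si bond survives these non-aqueous conditions.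

**Step 4**
Reactants: 8 4-(benzyloxy)-3-methoxy-2-(trimethylsilyl)phenyl trifluoromethanesulfonate; 9 tert-butyl isocyanide; 10 3-bromo-4-methoxybenzaldehyde
Product: 14 (1Z)-5-(benzyloxy)-3-(3-bromo-4-methoxyphenyl)-N-tert-butyl-4-methoxy-2-benzofuran-1(3H)-imine (racemic at C3), via aryne 11 (not isolated), via nitrilium aryl anion 12 (not isolated), via nitrilium alkoxide 13 (not isolated)
Conditions: 8 (1.0 equiv), 9 (1.2 equiv), 10 (1.5 equiv), KF (3 equiv), 18-crown-6 (3 equiv), THF, 0 °C → rt
Reagents that add atoms: none
Why: Fluoride attacks silicon and the C6 carbanion expels the C1 triflate to give aryne 11; the isocyanide carbon adds to C1, the aryne carbon remote from the C5 methoxy group, so that the aryl anion of 12 sits at C6 where the inductively withdrawing C5 oxygen stabilises it. This anion adds to the carbonyl of 10 (C6–C bond) and the alkoxide of 13 closes on the nitrilium carbon in a 5-exo-dig mode (C–O bond), which forms the five-membered iminolactone ring. The closest known reaction is the three-component coupling of arynes, isocyanides and aldehydes to 1-imino-1,3-dihydroisobenzofurans, which is known for 3-methoxybenzyne. The new stereocentre at C3 of the isobenzofuran is under no control element and should form racemic, which does not matter because step 6 turns it into the methylene bridge; the imine should adopt the Z geometry that keeps the tert-butyl group away from the peri hydrogen. The step needs regioselective capture of the aryne, secured by the C5 methoxy group (the C4 benzyloxy group is one carbon further away and has little influence), and it needs the ring B bromide to stay intact, which KF at 0 °C should allow. Slow release of the aryne by KF/18-crown-6 in THF keeps its concentration low, so the 1:1:1 adduct should be favoured over products containing two aryne units.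

**Step 5**
Reactants: 14 (1Z)-5-(benzyloxy)-3-(3-bromo-4-methoxyphenyl)-N-tert-butyl-4-methoxy-2-benzofuran-1(3H)-imine
Product: 15 5-(benzyloxy)-3-(3-bromo-4-methoxyphenyl)-4-methoxy-2-benzofuran-1(3H)-one (racemic)
Conditions: 1 M aq. HCl, THF, rt
Reagents that add atoms: water, O
Why: Acid hydrolysis of a cyclic imidate: water adds to the protonated C=N and the tetrahedral intermediate expels tert-butylammonium rather than the ring oxygen, leaving the lactone, while the benzyl ether, methyl ethers and aryl bromide are inert to dilute acid at rt.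

**Step 6**
Reactants: 15 5-(benzyloxy)-3-(3-bromo-4-methoxyphenyl)-4-methoxy-2-benzofuran-1(3H)-one
Product: 16 4-(benzyloxy)-2-(3-bromo-4-methoxybenzyl)-3-methoxybenzoic acid
Conditions: Et3SiH (5 equiv), CF3CO2H/CH2Cl2 (1:1), 0 °C → rt
Reagents that add atoms: none
Why: Ionic hydrogenation: CF3CO2H ionises the doubly benzylic lactone C–O bond to a diarylmethyl cation stabilised by the para methoxy group of ring B, Et3SiH delivers hydride irreversibly, the carboxyl carbon is untouched and the stereocentre becomes the CH2 bridge; any early loss of the O-benzyl group in the acid would only anticipate step 7.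

**Step 7**
Reactants: 16 4-(benzyloxy)-2-(3-bromo-4-methoxybenzyl)-3-methoxybenzoic acid
Product: 17 2-(3-bromo-4-methoxybenzyl)-4-hydroxy-3-methoxybenzoic acid
Conditions: BCl3 (3 equiv), C6HMe5 (3 equiv), CH2Cl2, −78 °C; then H2O
Reagents that add atoms: none
Why: Lewis acid debenzylation with a cation scavenger: at −78 °C BCl3 should cleave the aryl benzyl ether but not the two aryl methyl ethers or the aryl bromide, and pentamethylbenzene traps the benzyl cation by Friedel–Crafts alkylation so that it cannot C-benzylate ring A.

**Step 8**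
Reactants: 17 2-(3-bromo-4-methoxybenzyl)-4-hydroxy-3-methoxybenzoic acid
Product: 18 5-bromo-2-(3-bromo-4-methoxybenzyl)-4-hydroxy-3-methoxybenzoic acid
Conditions: Br2 (1.0 equiv), AcOH, rt
Reagents that add atoms: bromine, BrBr
Why: Electrophilic aromatic bromination: the free C4 hydroxyl is the strongest activator, its para position C1 and one ortho position C5 are substituted, so bromine should enter at C3 (the vanillic acid pattern), while the ring B anisole is deactivated by its bromine and blocked at its para position.

**Step 9**
Reactants: 18 5-bromo-2-(3-bromo-4-methoxybenzyl)-4-hydroxy-3-methoxybenzoic acid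
Product: 19 5-bromo-2-(3-bromo-4-hydroxybenzyl)-3,4-dihydroxybenzoic acid
Conditions: BBr3 (6 equiv), CH2Cl2, −78 °C → rt; then H2O, 0 °C
Reagents that add atoms: none
Why: BBr3 cleavage of both aryl methyl ethers (O-complexation, then bromide attack at methyl) should leave the aryl bromides and the diarylmethane intact, and acylation of ring B to an anthrone is not expected because the positions ortho to the bridge are meta to oxygen and deactivated by bromine.

**Step 10**
Reactants: 19 5-bromo-2-(3-bromo-4-hydroxybenzyl)-3,4-dihydroxybenzoic acid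
Product: 20 3-bromo-6-(3-bromo-4-hydroxybenzyl)-5-(hydroxymethyl)benzene-1,2-diol (target)
Conditions: BH3·THF (6 equiv), THF, 0 °C → rt; then H2O/THF, work-up at pH 5–6 without alcohols
Reagents that add atoms: none
Why: Borane reduction of a carboxylic acid through its acyloxyborane gives the primary alcohol; the three phenols only form aryloxyboranes that water cleaves, the aryl bromides are inert, and keeping the temperature at or below rt and avoiding acid and alcohols in the work-up should protect the para-hydroxybenzyl alcohol from over-reduction or ether formation.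

**Compound list**

1 | 4-(benzyloxy)-3-methoxyphenol | COc1cc(O)ccc1OCc1ccccc1 | starting material
2 | 4-(benzyloxy)-3-methoxyphenyl N-isopropylcarbamate | COc1cc(OC(=O)NC(C)C)ccc1OCc1ccccc1 | intermediate
3 | 4-(benzyloxy)-3-methoxyphenyl N-(tert-butyldimethylsilyl)-N-isopropylcarbamate | COc1cc(OC(=O)N(C(C)C)[Si](C)(C)C(C)(C)C)ccc1OCc1ccccc1 | intermediate
4 | [3-(benzyloxy)-6-{[N-(tert-butyldimethylsilyl)-N-isopropylcarbamoyl]oxy}-2-methoxyphenyl]lithium | COc1c([Li])c(OC(=O)N(C(C)C)[Si](C)(C)C(C)(C)C)ccc1OCc1ccccc1 | intermediate
5 | 4-(benzyloxy)-3-methoxy-2-(trimethylsilyl)phenyl N-(tert-butyldimethylsilyl)-N-isopropylcarbamate | COc1c([Si](C)(C)C)c(OC(=O)N(C(C)C)[Si](C)(C)C(C)(C)C)ccc1OCc1ccccc1 | intermediate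
6 | 4-(benzyloxy)-3-methoxy-2-(trimethylsilyl)phenyl N-isopropylcarbamate | COc1c([Si](C)(C)C)c(OC(=O)NC(C)C)ccc1OCc1ccccc1 | intermediate
7 | 4-(benzyloxy)-3-methoxy-2-(trimethylsilyl)phenol (present as its DBU-H phenoxide) | COc1c([Si](C)(C)C)c(O)ccc1OCc1ccccc1 | intermediate
8 | 4-(benzyloxy)-3-methoxy-2-(trimethylsilyl)phenyl trifluoromethanesulfonate | COc1c([Si](C)(C)C)c(OS(=O)(=O)C(F)(F)F)ccc1OCc1ccccc1 | intermediate
9 | tert-butyl isocyanide | [C-]#[N+]C(C)(C)C | starting material
10 | 3-bromo-4-methoxybenzaldehyde | COc1ccc(C=O)cc1Br | starting material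
11 | 4-(benzyloxy)-3-methoxybenzyne (4-(benzyloxy)-3-methoxy-1,2-didehydrobenzene) | COC1=C(OCc2ccccc2)C=CC#C1 | intermediate
12 | zwitterion with the N-tert-butylnitrilium group at C1 and the aryl anion at C6 | CC(C)(C)[N+]#Cc1ccc(OCc2ccccc2)c(OC)[c-]1 | intermediate
13 | zwitterion with the N-tert-butylnitrilium group at C1 and the (3-bromo-4-methoxyphenyl)methanolate at C6 (racemic) | CC(C)(C)[N+]#Cc1ccc(OCc2ccccc2)c(OC)c1C([O-])c1ccc(OC)c(Br)c1 | intermediate
14 | (1Z)-5-(benzyloxy)-3-(3-bromo-4-methoxyphenyl)-N-tert-butyl-4-methoxy-2-benzofuran-1(3H)-imine (racemic at C3) | CC(C)(C)/N=C1\OC(c2ccc(OC)c(Br)c2)c2c1ccc(OCc3ccccc3)c2OC | intermediate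
15 | 5-(benzyloxy)-3-(3-bromo-4-methoxyphenyl)-4-methoxy-2-benzofuran-1(3H)-one (racemic) | O=C1OC(c2ccc(OC)c(Br)c2)c2c1ccc(OCc3ccccc3)c2OC | intermediate
16 | 4-(benzyloxy)-2-(3-bromo-4-methoxybenzyl)-3-methoxybenzoic acid | OC(=O)c1ccc(OCc2ccccc2)c(OC)c1Cc1ccc(OC)c(Br)c1 | intermediate
17 | 2-(3-bromo-4-methoxybenzyl)-4-hydroxy-3-methoxybenzoic acid | OC(=O)c1ccc(O)c(OC)c1Cc1ccc(OC)c(Br)c1 | intermediate
18 | 5-bromo-2-(3-bromo-4-methoxybenzyl)-4-hydroxy-3-methoxybenzoic acid | OC(=O)c1cc(Br)c(O)c(OC)c1Cc1ccc(OC)c(Br)c1 | intermediate
19 | 5-bromo-2-(3-bromo-4-hydroxybenzyl)-3,4-dihydroxybenzoic acid | OC(=O)c1cc(Br)c(O)c(O)c1Cc1ccc(O)c(Br)c1 | intermediate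
20 | 3-bromo-6-(3-bromo-4-hydroxybenzyl)-5-(hydroxymethyl)benzene-1,2-diol | OCc1cc(Br)c(O)c(O)c1Cc1ccc(O)c(Br)c1 | target

**Step count**

Total: 10 steps. Longest linear sequence: 10 steps (1 → 20); 9 and 10 enter at step 4.

**Steps most likely to fail, with fallbacks**

Step 4. The aryne may be used up by competing paths (adducts with two aryne units, isocyanide adducts that are protonated before they meet the aldehyde, slow addition of the C6 anion to an electron-rich aldehyde), or aryne capture may leak to the other regiochemistry. The fallback builds the same phthalide by amide-directed ortho-lithiation; it sets out from aldehyde 10 and returns to the route at phthalide 15, so step 5 is not needed. Commercial 4-(benzyloxy)-3-methoxybenzoic acid F1 would be converted with SOCl2 into 4-(benzyloxy)-3-methoxybenzoyl chloride F2 and then with Et2NH into 4-(benzyloxy)-N,N-diethyl-3-methoxybenzamide F3. s-BuLi/TMEDA in THF at −78 °C should lithiate C6 between the amide and the C5 methoxy group to give the aryllithium F4. Addition of 10 at −78 °C should give the racemic hydroxy amide 4-(benzyloxy)-2-[(3-bromo-4-methoxyphenyl)(hydroxy)methyl]-N,N-diethyl-3-methoxybenzamide F5, which on heating with TsOH in toluene should lactonise to 15 with loss of diethylamine.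

Step 8. Ipso attack of bromine at C1, para to the free hydroxyl, could lead to loss of CO2, and ring B could be brominated ortho to its methoxy group. The fallback masks the carboxyl so that ipso attack cannot end in decarboxylation; it sets out from 17 and returns at 18. Esterification of 17 (MeOH, catalytic H2SO4, reflux) should give methyl 2-(3-bromo-4-methoxybenzyl)-4-hydroxy-3-methoxybenzoate F6. Bromination with NBS in MeCN at 0 °C, which is more selective for the phenol ring, should give methyl 5-bromo-2-(3-bromo-4-methoxybenzyl)-4-hydroxy-3-methoxybenzoate F7. Saponification (LiOH, THF/H2O, 50 °C, then acidification) should give 18.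

Step 10. The C1 benzylic C–O bond lies para to the C4 aryloxyborane and could ionise to a quinone methide that is reduced further to a methyl group; insoluble borate complexes could stall the reduction; the product could form ethers during work-up. The fallback removes the para donor during the reduction; it sets out from 19 and returns at 20. Acetylation of 19 (Ac2O, pyridine, rt, aqueous work-up to hydrolyse the mixed anhydride) should give 3,4-diacetoxy-2-(4-acetoxy-3-bromobenzyl)-5-bromobenzoic acid F8. BH3·SMe2 in THF at 0 °C should reduce only the carboxylic acid and give 4-{[2,3-bis(acetyloxy)-4-bromo-6-(hydroxymethyl)phenyl]methyl}-2-bromophenyl acetate F9. Hydrazine hydrate in THF at 0 °C should remove the three aryl acetates under non-acidic, alcohol-free conditions and give 20.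

**Further compounds**

F1 | step 4 | 4-(benzyloxy)-3-methoxybenzoic acid | COc1cc(C(=O)O)ccc1OCc1ccccc1
F2 | step 4 | 4-(benzyloxy)-3-methoxybenzoyl chloride | COc1cc(C(=O)Cl)ccc1OCc1ccccc1
F3 | step 4 | 4-(benzyloxy)-N,N-diethyl-3-methoxybenzamide | CCN(CC)C(=O)c1ccc(OCc2ccccc2)c(OC)c1
F4 | step 4 | [3-(benzyloxy)-6-(diethylcarbamoyl)-2-methoxyphenyl]lithium | CCN(CC)C(=O)c1ccc(OCc2ccccc2)c(OC)c1[Li]
F5 | step 4 | 4-(benzyloxy)-2-[(3-bromo-4-methoxyphenyl)(hydroxy)methyl]-N,N-diethyl-3-methoxybenzamide (racemic) | CCN(CC)C(=O)c1ccc(OCc2ccccc2)c(OC)c1C(O)c1ccc(OC)c(Br)c1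
F6 | step 8 | methyl 2-(3-bromo-4-methoxybenzyl)-4-hydroxy-3-methoxybenzoate | COC(=O)c1ccc(O)c(OC)c1Cc1ccc(OC)c(Br)c1
F7 | step 8 | methyl 5-bromo-2-(3-bromo-4-methoxybenzyl)-4-hydroxy-3-methoxybenzoate | COC(=O)c1cc(Br)c(O)c(OC)c1Cc1ccc(OC)c(Br)c1
F8 | step 10 | 3,4-diacetoxy-2-(4-acetoxy-3-bromobenzyl)-5-bromobenzoic acid | OC(=O)c1cc(Br)c(OC(C)=O)c(OC(C)=O)c1Cc1ccc(OC(C)=O)c(Br)c1
F9 | step 10 | 4-{[2,3-bis(acetyloxy)-4-bromo-6-(hydroxymethyl)phenyl]methyl}-2-bromophenyl acetate | OCc1cc(Br)c(OC(C)=O)c(OC(C)=O)c1Cc1ccc(OC(C)=O)c(Br)c1
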